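## Retrosynthetic overview

1. The (R)-quinol is taken from its racemate by chiral-phase chromatography; the racemate comes from singlet-oxygen para-hydroxylative dearomatisation of ring A of the fully aromatic tetradepside phenol, the step that creates the only stereocentre.
2. The three aryl ester bonds are cut in turn. They are made from the ring A end (A–B, then B–C, then C–D) by TFAA esterification; each phenol partner carries a formyl group as a latent carboxyl, oxidised after each coupling.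
3. Rings A and C derive from 2,5-dimethylresorcinol, rings B and D from 4,5-dimethylresorcinol, each by Vilsmeier formylation (chlorination for B, O-methylation for A and D).
4. No carbocycle is built: the four six-membered rings are bought, joined in the order A+B, then C, then D, and ring A is dearomatised last.

Assumption: ring letters run from the cyclohexadienone (ring A) to the benzoic acid terminus (ring D), and both dimethylresorcinols are taken as catalogue chemicals.

## Route

Step 1
Reactants: 1 2,5-dimethylbenzene-1,3-diol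
Product: 3 2,4-dihydroxy-3,6-dimethylbenzaldehyde, via iminium chloride 2 (not isolated)
Conditions: POCl3, DMF, MeCN, 0 °C to rt; then H2O, 50 °C
Reagents that add atoms: N,N-dimethylformamide, CN(C)C=O; water, O
Why: Vilsmeier–Haack formylation, in which the chloroiminium ion attacks the position para to one hydroxyl and ortho to the other (C4 and C6 are equivalent in the symmetric diol) and hydrolysis of 2 releases the aldehyde.

Step 2
Reactants: 3 2,4-dihydroxy-3,6-dimethylbenzaldehyde
Product: 5 4-(benzyloxy)-2-methoxy-3,6-dimethylbenzaldehyde, via monobenzyl ether 4 (not isolated)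
Conditions: BnBr (1.05 equiv), KHCO3, DMF, 40 °C; then MeI, K2CO3, 40 °C
Reagents that add atoms: benzyl bromide, BrCc1ccccc1; iodomethane, CI
Why: Two Williamson etherifications in one pot, since the weak base ionises only the free 4-OH (the 2-OH is hydrogen-bonded to the formyl group) and the stronger K2CO3/MeI pair then methylates the chelated 2-OH.

Step 3
Reactants: 5 4-(benzyloxy)-2-methoxy-3,6-dimethylbenzaldehyde
Product: 6 4-(benzyloxy)-2-methoxy-3,6-dimethylbenzoic acid
Conditions: NaClO2, NaH2PO4, 2-methyl-2-butene, t-BuOH/THF/H2O, 0 °C to rt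
Reagents that add atoms: sodium chlorite NaClO2, [Na+].[O-]Cl=O
Why: Pinnick oxidation converts the hindered aryl aldehyde to the acid without touching the benzyl ether, while 2-methyl-2-butene removes hypochlorous acid before it can chlorinate the electron-rich ring.

Step 4
Reactants: 7 4,5-dimethylbenzene-1,3-diol
Product: 9 2,4-dihydroxy-5,6-dimethylbenzaldehyde, via iminium chloride 8 (not isolated)
Conditions: POCl3, DMF, MeCN, 0 °C to rt; then H2O, 50 °C
Reagents that add atoms: N,N-dimethylformamide, CN(C)C=O; water, O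
Why: Vilsmeier–Haack formylation goes to C6 (para to one hydroxyl, ortho to the other) and not to the doubly flanked C2 between the hydroxyls, as it does with orcinol.

Step 5
Reactants: 9 2,4-dihydroxy-5,6-dimethylbenzaldehyde
Product: 10 3-chloro-2,4-dihydroxy-5,6-dimethylbenzaldehyde
Conditions: SO2Cl2 (1.05 equiv), Et2O, 0 °C to rt
Reagents that add atoms: sulfuryl chloride, O=S(=O)(Cl)Cl
Why: Electrophilic aromatic chlorination at C3, the only ring CH, which is activated by both flanking hydroxyls, so a single monochloride forms.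

Step 6
Reactants: 6 4-(benzyloxy)-2-methoxy-3,6-dimethylbenzoic acid; 10 3-chloro-2,4-dihydroxy-5,6-dimethylbenzaldehyde
Product: 12 2-chloro-4-formyl-3-hydroxy-5,6-dimethylphenyl 4-(benzyloxy)-2-methoxy-3,6-dimethylbenzoate (AB aldehyde), via mixed trifluoroacetic anhydride 11 (not isolated)
Conditions: (CF3CO)2O, toluene, 0 °C to rt
Reagents that add atoms: none
Why: Parish–Stock esterification, in which TFAA turns the 2,6-disubstituted acid into the acylium-like mixed anhydride 11 that reaches the hindered 4-OH of 10 while its 2-OH stays locked in a hydrogen bond to the formyl group.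

Step 7
Reactants: 12 AB aldehyde
Product: 13 4-{[4-(benzyloxy)-2-methoxy-3,6-dimethylbenzoyl]oxy}-3-chloro-2-hydroxy-5,6-dimethylbenzoic acid (AB acid)
Conditions: NaClO2, NaH2PO4, 2-methyl-2-butene, t-BuOH/THF/H2O, 0 °C to rt
Reagents that add atoms: sodium chlorite NaClO2, [Na+].[O-]Cl=O
Why: Pinnick oxidation is mild and slightly acidic, so the aryl ester, the aryl chloride and the free chelated phenol survive while the formyl group becomes the carboxyl for the next coupling.

Step 8
Reactants: 13 AB acid; 3 2,4-dihydroxy-3,6-dimethylbenzaldehyde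
Product: 15 4-formyl-3-hydroxy-2,5-dimethylphenyl 4-{[4-(benzyloxy)-2-methoxy-3,6-dimethylbenzoyl]oxy}-3-chloro-2-hydroxy-5,6-dimethylbenzoate (ABC aldehyde), via mixed trifluoroacetic anhydride 14 (not isolated)
Conditions: (CF3CO)2O, toluene, 0 °C to rt (13 and 3 premixed)
Reagents that add atoms: none
Why: Parish–Stock esterification with the usual para-depside selectivity, because the chelated and doubly flanked 2-hydroxyls of 13 and of 3 do not compete with the free 4-OH of 3 for the mixed anhydride 14.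

Step 9
Reactants: 15 ABC aldehyde
Product: 16 4-[(4-{[4-(benzyloxy)-2-methoxy-3,6-dimethylbenzoyl]oxy}-3-chloro-2-hydroxy-5,6-dimethylbenzoyl)oxy]-2-hydroxy-3,6-dimethylbenzoic acid (ABC acid)
Conditions: NaClO2, NaH2PO4, 2-methyl-2-butene (large excess), t-BuOH/THF/H2O, 0 °C to rt
Reagents that add atoms: sodium chlorite NaClO2, [Na+].[O-]Cl=O
Why: Pinnick oxidation of the salicylaldehyde-type formyl group, with excess alkene scavenger protecting the free C5–H position of ring C from chlorination.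

Step 10
Reactants: 9 2,4-dihydroxy-5,6-dimethylbenzaldehyde
Product: 18 4-(benzyloxy)-2-methoxy-5,6-dimethylbenzaldehyde, via monobenzyl ether 17 (not isolated)
Conditions: BnBr (1.05 equiv), KHCO3, DMF, 40 °C; then MeI, K2CO3, 40 °C
Reagents that add atoms: benzyl bromide, BrCc1ccccc1; iodomethane, CI
Why: The same one-pot pair of Williamson etherifications as in step 2, benzylating the free 4-OH first and then methylating the chelated 2-OH.

Step 11
Reactants: 18 4-(benzyloxy)-2-methoxy-5,6-dimethylbenzaldehyde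
Product: 19 4-hydroxy-2-methoxy-5,6-dimethylbenzaldehyde
Conditions: H2 (1 atm), 10% Pd/C, EtOAc, rt, stopped after 1 equiv H2
Reagents that add atoms: none
Why: Catalytic hydrogenolysis of the aryl benzyl ether is much faster under these neutral conditions than reduction of the electron-rich, doubly ortho-substituted aldehyde.

Step 12
Reactants: 16 ABC acid; 19 4-hydroxy-2-methoxy-5,6-dimethylbenzaldehyde
Product: 21 4-formyl-5-methoxy-2,3-dimethylphenyl 4-[(4-{[4-(benzyloxy)-2-methoxy-3,6-dimethylbenzoyl]oxy}-3-chloro-2-hydroxy-5,6-dimethylbenzoyl)oxy]-2-hydroxy-3,6-dimethylbenzoate (ABCD aldehyde), via mixed trifluoroacetic anhydride 20 (not isolated)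
Conditions: (CF3CO)2O, toluene, 0 °C to rt (16 and 19 premixed)
Reagents that add atoms: none
Why: Parish–Stock esterification of the only free, non-chelated phenol present (the 4-OH of 19) by the mixed anhydride 20 of the hindered acid.

Step 13
Reactants: 21 ABCD aldehyde
Product: 22 4-({4-[(4-{[4-(benzyloxy)-2-methoxy-3,6-dimethylbenzoyl]oxy}-3-chloro-2-hydroxy-5,6-dimethylbenzoyl)oxy]-2-hydroxy-3,6-dimethylbenzoyl}oxy)-2-methoxy-5,6-dimethylbenzoic acid (ABCD acid, ring A benzyl ether)
Conditions: NaClO2, NaH2PO4, 2-methyl-2-butene, t-BuOH/THF/H2O, 0 °C to rt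
Reagents that add atoms: sodium chlorite NaClO2, [Na+].[O-]Cl=O
Why: Pinnick oxidation unveils the ring D carboxylic acid of the target under conditions that leave three aryl esters, the aryl chloride and the benzyl ether intact.

Step 14
Reactants: 22 ABCD acid, ring A benzyl ether
Product: 23 4-({4-[(3-chloro-2-hydroxy-4-[(4-hydroxy-2-methoxy-3,6-dimethylbenzoyl)oxy]-5,6-dimethylbenzoyl)oxy]-2-hydroxy-3,6-dimethylbenzoyl}oxy)-2-methoxy-5,6-dimethylbenzoic acid (tetradepside phenol)
Conditions: H2 (1 atm), 10% Pd/C, EtOAc/THF, rt, stopped after 1 equiv H2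
Reagents that add atoms: none
Why: Hydrogenolysis of the single benzyl ether in neutral, base-free medium, where the aryl C–Cl bond is cleaved only slowly and the aryl esters are inert.

Step 15
Reactants: 23 tetradepside phenol
Product: 25 racemic 4-{[4-({3-chloro-2-hydroxy-4-[(1-hydroxy-2-methoxy-3,6-dimethyl-4-oxocyclohexa-2,5-diene-1-carbonyl)oxy]-5,6-dimethylbenzoyl}oxy)-2-hydroxy-3,6-dimethylbenzoyl]oxy}-2-methoxy-5,6-dimethylbenzoic acid, via hydroperoxide 24 (not isolated)
Conditions: O2 (1 atm), 5,10,15,20-tetraphenylporphyrin (C44H30N4, 1 mol %), white LEDs, CH2Cl2/MeOH 9:1, −20 °C; then Me2S, −20 °C to rt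
Reagents that add atoms: dioxygen, O=O
Why: Sensitised photooxygenation in which singlet oxygen adds para to the only non-chelated phenol, at the ring A carbon also activated by the ortho methoxy group, to give the 4-hydroperoxy-dienone 24 that Me2S reduces to the quinol; the new quaternary stereocentre forms without facial bias (racemate) and is resolved in step 16.

Step 16
Reactants: 25 racemic quinol tetradepside
Product: 26 4-{[4-({3-chloro-2-hydroxy-4-[((1R)-1-hydroxy-2-methoxy-3,6-dimethyl-4-oxocyclohexa-2,5-diene-1-carbonyl)oxy]-5,6-dimethylbenzoyl}oxy)-2-hydroxy-3,6-dimethylbenzoyl]oxy}-2-methoxy-5,6-dimethylbenzoic acid (target, CNP0248758.1)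
Conditions: preparative HPLC on cellulose tris(3,5-dichlorophenylcarbamate) chiral stationary phase, hexane/EtOH/CF3CO2H 70:30:0.1, rt
Reagents that add atoms: none
Why: Resolution by chromatography on a chiral stationary phase; the stereocentre is a quaternary carbinol that cannot epimerise, and the (R) enantiomer is identified by anomalous-dispersion X-ray analysis (chlorine present) or by comparing measured and computed ECD.

## Compound list

1 | 2,5-dimethylbenzene-1,3-diol | Cc1cc(O)c(C)c(O)c1 | starting material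
2 | N-[(2,4-dihydroxy-3,6-dimethylphenyl)methylidene]-N-methylmethanaminium chloride | C[N+](C)=Cc1c(C)cc(O)c(C)c1O.[Cl-] | intermediate
3 | 2,4-dihydroxy-3,6-dimethylbenzaldehyde | O=Cc1c(C)cc(O)c(C)c1O | intermediate
4 | 4-(benzyloxy)-2-hydroxy-3,6-dimethylbenzaldehyde | O=Cc1c(C)cc(OCc2ccccc2)c(C)c1O | intermediate
5 | 4-(benzyloxy)-2-methoxy-3,6-dimethylbenzaldehyde | COc1c(C)c(OCc2ccccc2)cc(C)c1C=O | intermediate
6 | 4-(benzyloxy)-2-methoxy-3,6-dimethylbenzoic acid | COc1c(C)c(OCc2ccccc2)cc(C)c1C(=O)O | intermediate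
7 | 4,5-dimethylbenzene-1,3-diol | Cc1cc(O)cc(O)c1C | starting material
8 | N-[(2,4-dihydroxy-5,6-dimethylphenyl)methylidene]-N-methylmethanaminium chloride | C[N+](C)=Cc1c(O)cc(O)c(C)c1C.[Cl-] | intermediate
9 | 2,4-dihydroxy-5,6-dimethylbenzaldehyde | O=Cc1c(O)cc(O)c(C)c1C | intermediate
10 | 3-chloro-2,4-dihydroxy-5,6-dimethylbenzaldehyde | O=Cc1c(O)c(Cl)c(O)c(C)c1C | intermediate
11 | 4-(benzyloxy)-2-methoxy-3,6-dimethylbenzoic trifluoroacetic anhydride | COc1c(C)c(OCc2ccccc2)cc(C)c1C(=O)OC(=O)C(F)(F)F | intermediate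
12 | 2-chloro-4-formyl-3-hydroxy-5,6-dimethylphenyl 4-(benzyloxy)-2-methoxy-3,6-dimethylbenzoate (AB aldehyde) | COc1c(C)c(OCc2ccccc2)cc(C)c1C(=O)Oc1c(C)c(C)c(C=O)c(O)c1Cl | intermediate
13 | 4-{[4-(benzyloxy)-2-methoxy-3,6-dimethylbenzoyl]oxy}-3-chloro-2-hydroxy-5,6-dimethylbenzoic acid (AB acid) | COc1c(C)c(OCc2ccccc2)cc(C)c1C(=O)Oc1c(C)c(C)c(C(=O)O)c(O)c1Cl | intermediate
14 | mixed anhydride of AB acid 13 and trifluoroacetic acid | COc1c(C)c(OCc2ccccc2)cc(C)c1C(=O)Oc1c(C)c(C)c(C(=O)OC(=O)C(F)(F)F)c(O)c1Cl | intermediate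
15 | 4-formyl-3-hydroxy-2,5-dimethylphenyl ester of AB acid 13 (ABC aldehyde) | COc1c(C)c(OCc2ccccc2)cc(C)c1C(=O)Oc1c(C)c(C)c(C(=O)Oc2cc(C)c(C=O)c(O)c2C)c(O)c1Cl | intermediate
16 | 4-[(4-{[4-(benzyloxy)-2-methoxy-3,6-dimethylbenzoyl]oxy}-3-chloro-2-hydroxy-5,6-dimethylbenzoyl)oxy]-2-hydroxy-3,6-dimethylbenzoic acid (ABC acid) | COc1c(C)c(OCc2ccccc2)cc(C)c1C(=O)Oc1c(C)c(C)c(C(=O)Oc2cc(C)c(C(=O)O)c(O)c2C)c(O)c1Cl | intermediate
17 | 4-(benzyloxy)-2-hydroxy-5,6-dimethylbenzaldehyde | O=Cc1c(O)cc(OCc2ccccc2)c(C)c1C | intermediate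
18 | 4-(benzyloxy)-2-methoxy-5,6-dimethylbenzaldehyde | COc1cc(OCc2ccccc2)c(C)c(C)c1C=O | intermediate
19 | 4-hydroxy-2-methoxy-5,6-dimethylbenzaldehyde | COc1cc(O)c(C)c(C)c1C=O | intermediate
20 | mixed anhydride of ABC acid 16 and trifluoroacetic acid | COc1c(C)c(OCc2ccccc2)cc(C)c1C(=O)Oc1c(C)c(C)c(C(=O)Oc2cc(C)c(C(=O)OC(=O)C(F)(F)F)c(O)c2C)c(O)c1Cl | intermediate
21 | 4-formyl-5-methoxy-2,3-dimethylphenyl ester of ABC acid 16 (ABCD aldehyde) | COc1c(C)c(OCc2ccccc2)cc(C)c1C(=O)Oc1c(C)c(C)c(C(=O)Oc2cc(C)c(C(=O)Oc3cc(OC)c(C=O)c(C)c3C)c(O)c2C)c(O)c1Cl | intermediate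
22 | ABCD acid with ring A 4-O-benzyl ether (name in step 13) | COc1c(C)c(OCc2ccccc2)cc(C)c1C(=O)Oc1c(C)c(C)c(C(=O)Oc2cc(C)c(C(=O)Oc3cc(OC)c(C(=O)O)c(C)c3C)c(O)c2C)c(O)c1Cl | intermediate
23 | tetradepside phenol with ring A as 4-hydroxy-2-methoxy-3,6-dimethylbenzoyl (name in step 14) | COc1c(C)c(O)cc(C)c1C(=O)Oc1c(C)c(C)c(C(=O)Oc2cc(C)c(C(=O)Oc3cc(OC)c(C(=O)O)c(C)c3C)c(O)c2C)c(O)c1Cl | intermediate
24 | racemic hydroperoxide with ring A as 1-hydroperoxy-2-methoxy-3,6-dimethyl-4-oxocyclohexa-2,5-diene-1-carbonyl | COC1=C(C)C(=O)C=C(C)C1(OO)C(=O)Oc1c(C)c(C)c(C(=O)Oc2cc(C)c(C(=O)Oc3cc(OC)c(C(=O)O)c(C)c3C)c(O)c2C)c(O)c1Cl | intermediate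
25 | racemic quinol tetradepside (both configurations at the ring A carbinol carbon) | COC1=C(C)C(=O)C=C(C)C1(O)C(=O)Oc1c(C)c(C)c(C(=O)Oc2cc(C)c(C(=O)Oc3cc(OC)c(C(=O)O)c(C)c3C)c(O)c2C)c(O)c1Cl | intermediate
26 | (R)-quinol tetradepside, CNP0248758.1 (name in step 16) | COC1=C(C)C(=O)C=C(C)[C@]1(O)C(=O)Oc1c(C)c(C)c(C(=O)Oc2cc(C)c(C(=O)Oc3cc(OC)c(C(=O)O)c(C)c3C)c(O)c2C)c(O)c1Cl | target

## Step count and risks

Total step count: 16. Longest linear sequence: 12 (steps 1, 2, 3, 6, 7, 8, 9, 12, 13, 14, 15, 16).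

**Step 15 (dearomatisation).** The ester-bearing phenol may capture singlet oxygen slowly, and the α-hydroperoxy aryl ester 24 can fragment with loss of the ring B phenol and CO2 to a quinone. The fallback sets out from 21 and comes back at 25. It moves the dearomatisation ahead of the release of the carboxylic acid and replaces the hydroperoxide pathway by a two-electron phenol oxidation at trivalent iodine. Hydrogenolysis of 21 (H2, 10% Pd/C, EtOAc) gives the phenol aldehyde 4-formyl-5-methoxy-2,3-dimethylphenyl 4-({3-chloro-2-hydroxy-4-[(4-hydroxy-2-methoxy-3,6-dimethylbenzoyl)oxy]-5,6-dimethylbenzoyl}oxy)-2-hydroxy-3,6-dimethylbenzoate F1. Oxidation with PhI(OAc)2 in MeCN/H2O at 0 °C, with water captured para to the phenol, gives the racemic quinol aldehyde 4-formyl-5-methoxy-2,3-dimethylphenyl 4-({3-chloro-2-hydroxy-4-[(1-hydroxy-2-methoxy-3,6-dimethyl-4-oxocyclohexa-2,5-diene-1-carbonyl)oxy]-5,6-dimethylbenzoyl}oxy)-2-hydroxy-3,6-dimethylbenzoate F2. Pinnick oxidation of F2 then delivers 25.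

**Step 12 (last esterification).** The largest acid, carrying two free ortho hydroxyls, may self-condense or couple poorly. The fallback sets out from 3 and comes back at 21; it changes the 3+1 union into a 2+2 union. Step 2 is stopped after the benzylation and 4 is isolated. Pinnick oxidation of 4 gives 4-(benzyloxy)-2-hydroxy-3,6-dimethylbenzoic acid F3. TFAA activation forms 4-(benzyloxy)-2-hydroxy-3,6-dimethylbenzoic trifluoroacetic anhydride F4 in the flask, which acylates 19 to give 4-formyl-5-methoxy-2,3-dimethylphenyl 4-(benzyloxy)-2-hydroxy-3,6-dimethylbenzoate F5. Hydrogenolysis (H2, 10% Pd/C, EtOAc) gives 4-formyl-5-methoxy-2,3-dimethylphenyl 2,4-dihydroxy-3,6-dimethylbenzoate F6. The smaller AB acid 13, activated as 14 exactly as in step 8, then acylates the free 4-OH of F6 to give 21.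

**Step 16 (resolution).** It discards at least half of the material, and baseline separation of a polar free acid is not assured. The fallback sets out from 23 and comes back at 26, bypassing 25. It is a catalyst-controlled enantioselective hydrative dearomatisation with the C2-symmetric chiral aryl iodide 2,2'-[(2-iodo-1,3-phenylene)bis(oxy)]bis(N-mesitylpropanamide) (C30H35IN2O4, 10 mol %) and mCPBA as terminal oxidant in MeCN/H2O at −20 °C. The catalyst antipode that delivers (R)-26 is fixed in a pilot run (both derive from the two lactic acids), and enantiopurity is completed by crystallisation. No new compound arises (F0).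

## Further compounds

F1 | step 15 | 4-formyl-5-methoxy-2,3-dimethylphenyl 4-({3-chloro-2-hydroxy-4-[(4-hydroxy-2-methoxy-3,6-dimethylbenzoyl)oxy]-5,6-dimethylbenzoyl}oxy)-2-hydroxy-3,6-dimethylbenzoate | COc1c(C)c(O)cc(C)c1C(=O)Oc1c(C)c(C)c(C(=O)Oc2cc(C)c(C(=O)Oc3cc(OC)c(C=O)c(C)c3C)c(O)c2C)c(O)c1Cl
F2 | step 15 | racemic 4-formyl-5-methoxy-2,3-dimethylphenyl 4-({3-chloro-2-hydroxy-4-[(1-hydroxy-2-methoxy-3,6-dimethyl-4-oxocyclohexa-2,5-diene-1-carbonyl)oxy]-5,6-dimethylbenzoyl}oxy)-2-hydroxy-3,6-dimethylbenzoate | COC1=C(C)C(=O)C=C(C)C1(O)C(=O)Oc1c(C)c(C)c(C(=O)Oc2cc(C)c(C(=O)Oc3cc(OC)c(C=O)c(C)c3C)c(O)c2C)c(O)c1Cl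
F3 | step 12 | 4-(benzyloxy)-2-hydroxy-3,6-dimethylbenzoic acid | Cc1cc(OCc2ccccc2)c(C)c(O)c1C(=O)O
F4 | step 12 | 4-(benzyloxy)-2-hydroxy-3,6-dimethylbenzoic trifluoroacetic anhydride | Cc1cc(OCc2ccccc2)c(C)c(O)c1C(=O)OC(=O)C(F)(F)F
F5 | step 12 | 4-formyl-5-methoxy-2,3-dimethylphenyl 4-(benzyloxy)-2-hydroxy-3,6-dimethylbenzoate | Cc1cc(OCc2ccccc2)c(C)c(O)c1C(=O)Oc1cc(OC)c(C=O)c(C)c1C
F6 | step 12 | 4-formyl-5-methoxy-2,3-dimethylphenyl 2,4-dihydroxy-3,6-dimethylbenzoate | Cc1cc(O)c(C)c(O)c1C(=O)Oc1cc(OC)c(C=O)c(C)c1C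
F0 | step 16 | none | none
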